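**Retrosynthetic overview**
- Feature: on ring A the oxygens O1 (on C8a), O5 and O7 lie ortho, ortho and para to C4a, the carbon that carries the C4 carbonyl. C8a–O1, C5–O and C7–O can therefore each be made by addition–elimination on a 2,4,6-trifluorobenzoyl group.
- Disconnections, backwards: the three O–benzyl bonds and Na+/H+ exchange (last), 3'-O–S (sulfation of the one free phenol), 3'-O–MOM, C5–O and C7–O (fluoride for benzyloxide), O1–C8a (ring C), C3–C4 (enolate acylation).
- Rings A and B are bought as arenes. Ring C is the only ring built, closed by the C2 enolate oxygen of a 1,3-diketone on an ortho C–F of ring A.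
- Ring B carries 4'-OBn and 3'-OMOM from the outset, so that mild acid later frees the 3'-OH alone. The target has no stereocentre.

Key step: step 4

Assumption: the target is taken as drawn, the free hydrogen sulfate; because aryl hydrogen sulfates hydrolyse under their own acidity, the ester is carried as its sodium salt and protonated only in the last operation, in the cold.

**Step 1**
Reactants: 1 3',4'-dihydroxyacetophenone
Product: 2 4'-(benzyloxy)-3'-hydroxyacetophenone
Conditions: BnBr (1.0 equiv), Li2CO3 (1.5 equiv), DMF, 50 °C
Reagents that add atoms: benzyl bromide, BrCc1ccccc1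
Why: Williamson etherification in which the 4'-OH, conjugated para to the acetyl group, is the more acidic phenol, so the weak base should ionise it preferentially and one equivalent of benzyl bromide should alkylate there and leave the 3'-OH free.

**Step 2**
Reactants: 2 4'-(benzyloxy)-3'-hydroxyacetophenone
Product: 3 4'-(benzyloxy)-3'-(methoxymethoxy)acetophenone
Conditions: MOMCl (1.5 equiv), iPr2NEt (2 equiv), CH2Cl2, 0 °C to rt
Reagents that add atoms: chloromethyl methyl ether (MOMCl), COCCl
Why: Standard MOM acetal protection of a phenol (O-alkylation by the oxocarbenium-like chloromethyl ether under amine base), which touches neither the ketone nor the benzyl ether.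

**Step 3**
Reactants: 3 4'-(benzyloxy)-3'-(methoxymethoxy)acetophenone; 4 2,4,6-trifluorobenzoyl chloride
Product: 7 1-[4-(benzyloxy)-3-(methoxymethoxy)phenyl]-3-(2,4,6-trifluorophenyl)propane-1,3-dione, via lithium enolate 5 (not isolated), via lithium diketonate 6 (not isolated)
Conditions: LiN(SiMe3)2 (2.1 equiv), THF, −78 °C; then 4 (1.0 equiv), −78 °C; cold 0.5 M HCl quench
Reagents that add atoms: none
Why: Crossed Claisen-type C-acylation of a preformed lithium enolate by an aroyl chloride, in which the second equivalent of the hindered, non-nucleophilic amide base takes up the acidic product as its chelated lithium salt 6, stopping proton transfer to unreacted enolate and further acylation, while the low temperature keeps the C–F bonds intact.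

**Step 4**
Reactants: 7 1-[4-(benzyloxy)-3-(methoxymethoxy)phenyl]-3-(2,4,6-trifluorophenyl)propane-1,3-dione
Product: 9 4'-(benzyloxy)-5,7-difluoro-3'-(methoxymethoxy)flavone, via potassium diketonate 8 (not isolated)
Conditions: K2CO3 (dried, 2 equiv), dry DMF (0.05 M), rt to 50 °C
Reagents that add atoms: none
Why: K2CO3 turns the acidic 1,3-diketone 7 into the delocalised enolate 8, whose oxygen on C2 adds to one fluorine-bearing ortho carbon of the trifluorophenyl ring (the future C8a) to give a Meisenheimer anion stabilised by the C4 carbonyl on the neighbouring C4a and inductively by the two other fluorines, and loss of fluoride then forms O1–C8a. The closest known reaction type is the base-mediated cyclisation of 1-(2-fluoroaryl)propane-1,3-diones to chromones and flavones, an intramolecular SNAr O-arylation. Ring C closes as a six-membered ring; the closure counts as 6-exo-trig if the arene bond C8a=C8 is taken as the acceptor and as 6-endo-trig if C8a=C4a, the bond that passes the charge to the carbonyl, is taken, and both modes are favoured. No stereocentre is formed. The step needs attack through oxygen, at an ortho and not the para fluorine, and within the molecule: attack by C3 or by the C4 oxygen would have to close a four-membered ring, the two ortho fluorines are interchanged by rotation about C4–C4a and lead to the same product, and the para fluorine can only be reached by a second molecule, which dilution and the low nucleophilicity of a stabilised diketonate disfavour. Dried K2CO3 and dry DMF keep hydroxide out, so retro-Claisen cleavage of the electron-poor aroyl group should not compete.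

**Step 5**
Reactants: 9 4'-(benzyloxy)-5,7-difluoro-3'-(methoxymethoxy)flavone; 10 benzyl alcohol
Product: 13 4',5,7-tris(benzyloxy)-3'-(methoxymethoxy)flavone, via sodium benzyloxide 11 (not isolated), via 7-benzyloxy-5-fluoroflavone intermediate 12 (not isolated)
Conditions: 10 (2.6 equiv), NaH (2.5 equiv), THF, 0 °C until gas evolution ends; then 9, THF–NMP, 0 to 60 °C, anhydrous
Reagents that add atoms: none
Why: Twofold intermolecular SNAr by benzyloxide at C7 (para to C4a, expected first in a dipolar medium) and C5 (ortho to C4a), feasible because the ring A oxygens are all meta to one another, so the first benzyloxy group does not push electron density onto the carbons that carry the charge of the second Meisenheimer anion, while alkoxide addition at C2 is reversible without water and NMP avoids the amine by-products of DMF under strong base.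

**Step 6**
Reactants: 13 4',5,7-tris(benzyloxy)-3'-(methoxymethoxy)flavone
Product: 14 4',5,7-tris(benzyloxy)-3'-hydroxyflavone
Conditions: conc. HCl (cat.), MeOH–THF, 45 °C
Reagents that add atoms: none
Why: Acid-catalysed acetal exchange (MOM cleavage through the oxocarbenium ion, trapped by methanol) is far faster than cleavage of aryl benzyl ethers, so mild HCl should free only the 3'-OH.

**Step 7**
Reactants: 14 4',5,7-tris(benzyloxy)-3'-hydroxyflavone
Product: 16 sodium 4',5,7-tris(benzyloxy)flavon-3'-yl sulfate, via pyridinium sulfate 15 (not isolated)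
Conditions: SO3·pyridine (3 equiv), pyridine, rt to 40 °C; then aq. NaHCO3, co-evaporation with toluene, chromatography (CH2Cl2–MeOH)
Reagents that add atoms: sulfur trioxide–pyridine complex, O=S(=O)([O-])[n+]1ccccc1; sodium hydrogen carbonate, [Na+].OC([O-])=O
Why: O-sulfation of the only free phenol with the SO3·pyridine complex, followed by cation exchange with NaHCO3, which gives a base-stable sodium aryl sulfate and removes pyridine, a moderator of Pd/C towards benzyl ethers.

**Step 8**
Reactants: 16 sodium 4',5,7-tris(benzyloxy)flavon-3'-yl sulfate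
Product: 18 luteolin 3'-sulfate, via sodium luteolin 3'-sulfate 17 (not isolated)
Conditions: H2 (1 atm), 10% Pd/C, MeOH–THF, rt, stopped after uptake of 3 equiv H2; filter; then sulfonic acid cation-exchange resin (H+ form), H2O–MeOH, 0–5 °C; freeze-dry at once
Reagents that add atoms: none
Why: Catalytic hydrogenolysis of three aryl benzyl ethers over Pd/C under neutral conditions, to which aryl sulfate salts and the flavone C2–C3 double bond are normally inert at 1 atm, followed by Na+/H+ exchange on a strongly acidic resin in the cold to release the hydrogen sulfate.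

**Compound list**
1 | 3',4'-dihydroxyacetophenone | CC(=O)c1ccc(O)c(O)c1 | starting material
2 | 4'-(benzyloxy)-3'-hydroxyacetophenone | CC(=O)c1ccc(OCc2ccccc2)c(O)c1 | intermediate
3 | 4'-(benzyloxy)-3'-(methoxymethoxy)acetophenone | CC(=O)c1ccc(OCc2ccccc2)c(OCOC)c1 | intermediate
4 | 2,4,6-trifluorobenzoyl chloride | O=C(Cl)c1c(F)cc(F)cc1F | starting material
5 | lithium enolate of 3 | [Li+].C=C([O-])c1ccc(OCc2ccccc2)c(OCOC)c1 | intermediate
6 | lithium (Z)-enolate (chelated diketonate) of 7 | [Li+].[O-]/C(=C\C(=O)c1c(F)cc(F)cc1F)c1ccc(OCc2ccccc2)c(OCOC)c1 | intermediate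
7 | 1-[4-(benzyloxy)-3-(methoxymethoxy)phenyl]-3-(2,4,6-trifluorophenyl)propane-1,3-dione (largely enolised, drawn as the diketone) | O=C(CC(=O)c1ccc(OCc2ccccc2)c(OCOC)c1)c1c(F)cc(F)cc1F | intermediate
8 | potassium (Z)-enolate of 7, anionic oxygen on the future C2 | [K+].[O-]/C(=C\C(=O)c1c(F)cc(F)cc1F)c1ccc(OCc2ccccc2)c(OCOC)c1 | intermediate
9 | 4'-(benzyloxy)-5,7-difluoro-3'-(methoxymethoxy)flavone | O=c1cc(-c2ccc(OCc3ccccc3)c(OCOC)c2)oc2cc(F)cc(F)c12 | intermediate
10 | benzyl alcohol | OCc1ccccc1 | starting material
11 | sodium benzyloxide | [Na+].[O-]Cc1ccccc1 | intermediate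
12 | 4',7-bis(benzyloxy)-5-fluoro-3'-(methoxymethoxy)flavone | O=c1cc(-c2ccc(OCc3ccccc3)c(OCOC)c2)oc2cc(OCc3ccccc3)cc(F)c12 | intermediate
13 | 4',5,7-tris(benzyloxy)-3'-(methoxymethoxy)flavone | O=c1cc(-c2ccc(OCc3ccccc3)c(OCOC)c2)oc2cc(OCc3ccccc3)cc(OCc3ccccc3)c12 | intermediate
14 | 4',5,7-tris(benzyloxy)-3'-hydroxyflavone | O=c1cc(-c2ccc(OCc3ccccc3)c(O)c2)oc2cc(OCc3ccccc3)cc(OCc3ccccc3)c12 | intermediate
15 | pyridinium 4',5,7-tris(benzyloxy)flavon-3'-yl sulfate | O=c1cc(-c2ccc(OCc3ccccc3)c(OS(=O)(=O)[O-])c2)oc2cc(OCc3ccccc3)cc(OCc3ccccc3)c12.c1cc[nH+]cc1 | intermediate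
16 | sodium 4',5,7-tris(benzyloxy)flavon-3'-yl sulfate | O=c1cc(-c2ccc(OCc3ccccc3)c(OS(=O)(=O)[O-])c2)oc2cc(OCc3ccccc3)cc(OCc3ccccc3)c12.[Na+] | intermediate
17 | sodium luteolin 3'-sulfate | O=c1cc(-c2ccc(O)c(OS(=O)(=O)[O-])c2)oc2cc(O)cc(O)c12.[Na+] | intermediate
18 | luteolin 3'-sulfate | O=c1cc(-c2ccc(O)c(OS(=O)(=O)O)c2)oc2cc(O)cc(O)c12 | target

**Step count**
- Total step count: 8
- Longest linear sequence: 8 steps (1 to 18)

**Steps most likely to fail**

**Step 5.**
- Risk: the exchange at C5 may stall once the first benzyloxy group is in place. The harsher conditions then needed may let benzyloxide add at C2 and open ring C irreversibly.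
- Fallback: it sets out from 9. One equivalent of 11 at 0 °C stops the reaction at 12, which is now isolated.
- 12 is treated with (E)-benzaldoxime and Cs2CO3 in DMSO at about 60 °C. The oximate is an alpha-effect oxygen nucleophile, far less basic than an alkoxide, and serves as a hydroxide surrogate. It should displace the 5-fluoride to give the O-aryl benzaldoxime ether F1.
- F1 fragments under the same base to benzonitrile and, after acidification, 4',7-bis(benzyloxy)-5-hydroxy-3'-(methoxymethoxy)flavone F2.
- Benzylation of the chelated 5-OH (BnBr, K2CO3, DMF, 60 °C) comes back to the route at 13.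

**Step 8.**
- Risk: hydrogenolysis of an ionic substrate that may still carry traces of pyridine can be slow. Long exposure may then begin to saturate C2–C3, and the sulfate may be lost by solvolysis during the prolonged reaction and handling.
- Fallback: it sets out from 14 and masks the sulfate as a neutral diester.
- Deprotonation with NaN(SiMe3)2 in THF at −78 °C and reaction with isobutyl chlorosulfate should give isobutyl 4',5,7-tris(benzyloxy)flavon-3'-yl sulfate F3. It can be purified on silica free of any amine.
- Hydrogenolysis (H2, Pd/C, EtOAc–THF) of this neutral compound gives isobutyl luteolin-3'-yl sulfate F4.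
- SN2 dealkylation with NaI in acetone at 55 °C removes the isobutyl group. This comes back to the route at 17, which should separate from acetone as the sodium salt and then goes onto the acid resin as in step 8.

**Step 3.**
- Risk: O-acylation of the enolate, a second acylation of the diketonate and consumption of the acid chloride by the excess amide base may erode the C-acylation. Partial ring closure on warming would be harmless, since it only anticipates step 4.
- Fallback: it sets out from 3 and replaces acylation by aldol addition and oxidation.
- Enolate 5 (LiN(SiMe3)2, 1.05 equiv, THF, −78 °C) is added to 2,4,6-trifluorobenzaldehyde and quenched cold. This gives the racemic aldol 1-[4-(benzyloxy)-3-(methoxymethoxy)phenyl]-3-hydroxy-3-(2,4,6-trifluorophenyl)propan-1-one F5.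
- The carbinol centre of F5 is then erased by Dess–Martin periodinane (NaHCO3, CH2Cl2, rt), coming back to the route at 7.

**Further compounds**
F1 | step 5 | (E)-benzaldehyde O-[4',7-bis(benzyloxy)-3'-(methoxymethoxy)flavon-5-yl]oxime | O=c1cc(-c2ccc(OCc3ccccc3)c(OCOC)c2)oc2cc(OCc3ccccc3)cc(O/N=C/c3ccccc3)c12
F2 | step 5 | 4',7-bis(benzyloxy)-5-hydroxy-3'-(methoxymethoxy)flavone | O=c1cc(-c2ccc(OCc3ccccc3)c(OCOC)c2)oc2cc(OCc3ccccc3)cc(O)c12
F3 | step 8 | isobutyl 4',5,7-tris(benzyloxy)flavon-3'-yl sulfate | O=c1cc(-c2ccc(OCc3ccccc3)c(OS(=O)(=O)OCC(C)C)c2)oc2cc(OCc3ccccc3)cc(OCc3ccccc3)c12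
F4 | step 8 | isobutyl luteolin-3'-yl sulfate | O=c1cc(-c2ccc(O)c(OS(=O)(=O)OCC(C)C)c2)oc2cc(O)cc(O)c12
F5 | step 3 | 1-[4-(benzyloxy)-3-(methoxymethoxy)phenyl]-3-hydroxy-3-(2,4,6-trifluorophenyl)propan-1-one (racemic) | O=C(CC(O)c1c(F)cc(F)cc1F)c1ccc(OCc2ccccc2)c(OCOC)c1
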